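The ratio of E to Q at a fixed clock time is the number I carry from run to run. I call it the split S, a selectivity. X and the reagent Z give both products with the catalyst L present, and the question is what S does when a setting is turned.

| flask | X | Z | L | remark | time |
|---|---|---|---|---|---|
| grey | 1.5 M | 1.42 M | 1.5 mM | run made earlier |  |
| red | 1.5 M | 1.42 M | 2.2 mM | run made earlier |  |
| green | 1.5 M | 0.71 M | 3 mM | run made earlier |  |
| flask | 1.5 M | 1.42 M | 3.0 mM |  | 12 h |

| run | time / h | E / % | Q / % |
|---|---|---|---|
| grey | 1.50 | 33.9 | 8.1 |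
| grey | 3.00 | 42.5 | 10.6 |
| grey | 5.00 | 45.1 | 14.0 |
| grey | 6.00 | 44.5 | 14.8 |
| grey | 8.00 | 43.3 | 17.3 |
| grey | 10.0 | 43.1 | 18.4 |
| grey | 12.0 | 41.5 | 19.6 |
| red | 1.50 | 34.8 | 8.1 |
| red | 3.00 | 42.3 | 11.7 |
| red | 5.00 | 45.2 | 13.6 |
| red | 6.00 | 44.3 | 15.0 |
| red | 8.00 | 43.6 | 17.6 |
| red | 10.0 | 42.5 | 19.4 |
| red | 12.0 | 40.7 | 20.4 |
| green | 1.00 | 15.5 | 3.4 |
| green | 3.00 | 24.8 | 6.5 |
| green | 6.00 | 25.3 | 9.3 |
| green | 8.00 | 25.0 | 10.1 |
| green | 12.0 | 23.7 | 11.4 |

(readings scatter by 0.5 percentage points)

* ratio of E to Q at 5.0 min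
* ratio of E to Q at 1.0 h
* ratio of E to Q at 12 h

- the earlier runs were read with a standard deviation of 0.5 percentage points

I turn L first. By hand, going from grey's 1.5 mM to red's 2.2 mM should move S if L matters. At 12 h the readings go from 2.12 to 2.00, a step of 0.122, in readings with a scatter of 0.5 points, so I draw no firm slope from it. I need none: green ran at 3 mM, the L of the flask, and its split at 12 h, the ratio of its E to its Q, reads 2.08.

Z comes next, and green holds half the Z of the flask. By hand, less Z means less product, yet S stays put if E and Q shrink together. They do, though green also holds more L than red, so two settings differ in this comparison: at 12 h green's E is 58.2 % of red's and its Q 55.9 % of red's. So I carry green's splits to the flask unchanged, 2.08 at 12 h and 4.56 at 1.0 h. Green's first reading comes later than 5.0 min, so I give no number of my own there.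

The forecast says 5.6 at 5.0 min, 4.6 at 1.0 h and 2.05 at 12 h, with the ground “I therefore expect the flask to track red.” It names red where I take green, and at 12 h we stand 0.0300 apart.

The flask gives 5.01, 4.53 and 1.94, so the forecast holds within the margins at each time, and my 2.08, still a reading of green with that run's scatter, lies 0.140 above the flask's ratio at 12 h.

    X + Z ⇌ E (K = 2.10 M⁻¹, k = 9.60 × 10⁻⁵ M⁻¹ s⁻¹)
    X + Z ⇌ Q (K = 1.60 M⁻¹, k = 1.90 × 10⁻⁵ M⁻¹ s⁻¹)
    E + L ⇌ Q + L, rate k3*[L]*[E] forward; the back reaction follows from the equilibrium constant (k = 0.00160 M⁻¹ s⁻¹)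

A neighbouring flask has 0.35 M of Z, a quarter of the charge here, with L unchanged. The same reckoning gives 2.08 for it again. That neighbour shows 4.55 at 1.0 h, and at 12 h it still holds 81.3 % of its X, with E at 12.3 % and Q at 6.36 %, a ratio of 1.94.

The earlier runs and the new flask were generated by integration from invented constants; noise was put on by code.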